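**Assumptions (remarks on the chemistry).** Compounds 10–22 and 25 are racemic and are drawn and named as the enantiomer that leads to 27. Tetraene 9 is expected to cyclize near room temperature, so it is generated and consumed in one flask. (R)-Danshensu is taken as the free acid; its sodium salt would need one equivalent less base in step 13. Steps 5 and 14 each join two molecules of one compound (6 and 24); the compound stands once among the reactants and its second molecule is entered as the atom-donating partner.

## The problem

The target is the bis[(R)-danshensu] ester of a 3,4-diarylcyclobutane-1,2-dicarboxylic acid with four contiguous ring stereocentres, (1R,2R,3R,4R). The two carboxyls are trans, the two catechol rings are trans, and each carboxyl is cis to the aryl on the neighbouring carbon (C1/C4 and C2/C3). This twofold-symmetric array is not the all-trans thermodynamic minimum, so it cannot be reached by simple equilibration. C1 and C2 are enolizable and drift toward the all-trans isomer, whereas the benzylic centres C3 and C4 are fixed once made and must therefore dictate C1 and C2. The absolute sense of the ring cannot be induced by the two side-chain stereocentres, which come from (R)-3-(3,4-dihydroxyphenyl)lactic acid. Four catechols, two α-acyloxy carboxylic acids and two hindered esters will not survive hydroxide, alkoxide, oxidants or strong acid, so the phenols and acids must be released together in a neutral last step. The feature that opens a pericyclic entry is that ring carbons C1–C4 plus the two carboxyl carbons are six of the eight carbons of a 7,8-diarylbicyclo[4.2.0]octa-2,4-diene. The two extra diene carbons can be excised oxidatively, and the trans aryl groups on C3/C4 are what thermal 8π conrotation of an (E,Z,Z,E)-1,8-diaryloctatetraene delivers.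

## Retrosynthesis

**27 ⇐ 26.** Ten O–benzyl bonds (eight aryl ethers, two esters) are cut. One neutral hydrogenolysis releases every sensitive group at once; methyl ethers or acetonides would need Lewis or Brønsted acids that the esters and C1/C2 would not tolerate. The forward step only has to leave the cyclobutane and the aliphatic esters alone.

**26 ⇐ 22 + 24.** The two ester C–O bonds are cut on the acyl side, giving the twofold-symmetric diacid 22 and two molecules of the protected hydroxy ester 24 (one step from danshensu 23). Opening a lactone precursor directly with 24 would save a step, but it asks a hindered secondary alkoxide to attack reversibly and invites scrambling of its own benzyl ester. Acylation by the bis(acid chloride) 25 is the conventional alternative. Because 22 is racemic and 24 enantiopure, this step is also the resolution: the two diastereomeric bis-esters are lactate-type resolving esters, and the one with the (1R,2R,3R,4R) ring is 26.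

**22 ⇐ 20 ⇐ 18.** Each aryl C–H ortho to the ring is traced back to a C–O bond (triflate 20). Each of these oxygens is then tied to the carboxyl on the neighbouring ring carbon, giving bislactone 18, which belongs to the class of anti head-to-head coumarin dimers. The extra oxygen is a temporary relay whose only purpose is to hold C1 and C2 cis to their aryl neighbours. Forward, the lactones are opened with allyl alcohol and the phenoxides trapped as triflates (via 19). One palladium/formate operation then removes the allyl groups and the triflates (via 21). Allyl is chosen because it is a small primary alcohol that can be used in excess and is later lost under the same conditions that reduce the triflate.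

**18 ⇐ 16 ⇐ 14.** The lactone C–O bond at C2 and the configuration of C2 are disconnected. The cascade gives the cis-diacid 14, (1R,2S,3R,4R), in which only the C1 carboxyl is cis to an aryl group. Base equilibration would invert C1 (toward all-trans), not C2. Instead, deprotection lets C1 lactonize (16, via 15), which locks it. The C2 acid is then activated so that it stereomutates through ketene 17 and is captured by the C3 phenol. Only the cis-fused lactone can form, so the bislactone is the one doubly closed product.

**14 ⇐ 13 ⇐ 11.** The two carboxyl carbons are reconnected through a two-carbon unit to give the cyclohexadiene ring of 11. Forward, exhaustive dihydroxylation (tetraol 12), periodate cleavage (dialdehyde 13) and chlorite oxidation are chemoselective for alkene, diol and aldehyde in the presence of alkoxyarenes; ozone or ruthenium oxidants are not.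

**11 ⇐ 10 ⇐ 9 ⇐ 8 (key).** The cyclobutane C1–C2 bond (6π) and C3–C4 bond (8π) are cut, leaving the acyclic, achiral tetraene 9, whose four alkene geometries carry all the stereochemical information. Compound 9 is made in situ from dienediyne 8 by twofold syn semi-hydrogenation. No other disconnection of the ring sets four centres from alkene geometry alone.

**8 ⇐ 6 ⇐ 4 + 5 ⇐ 3 ⇐ 2 ⇐ 1.** The central sp–sp bond is an oxidative homocoupling of two molecules of the alkyne (via 7), the sp–sp2 bonds a Sonogashira coupling of (E)-vinyl iodide 4 with trimethylsilylacetylene 5, and the E-alkene a Takai olefination of aldehyde 3. Compound 3 comes from 2,4,5-trihydroxybenzaldehyde 1 by regioselective benzylation (2) and MOM protection. The symmetry of the target means one arm is built once and dimerized.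

## Roads not taken

**Alternative 1:** The cut is at the two ring–aryl bonds. Forward, the enantiopure trans-diamide A2 would be arylated twice with aryl iodide A3 under Pd(OAc)2/AgOAc. Each quinolin-8-yl amide steers divalent palladium to the cis C–H bond of its neighbouring methylene, giving A1.
- Merits: each directing group places an aryl cis to its own carbonyl, exactly the C1/C4 and C2/C3 relationship. The trans aryls follow from the trans diamide, and the absolute configuration comes from A2. There is no racemate, no relay oxygen and no diastereomer separation, and the route is roughly half as long.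
- Weak points: the second arylation occurs next to a new bulky, electron-rich aryl group on a strained ring, under hot acetate conditions with stoichiometric silver. Both auxiliary amides must then be cleaved by activating or strongly basic conditions on a ring whose contra-thermodynamic cis carbonyl/aryl relationships are lost if C1 or C2 enolizes.
- Comparison: on step count and absolute stereocontrol this road is better, and that is conceded. The chosen plan sets against it a ring stereochemistry fixed by orbital symmetry with no selectivity to tune, C1 and C2 held in lactones during the manipulations, and no late amide cleavage.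

**Alternative 2:** The cut is at C1–C4 and C2–C3. Forward, photoexcited stilbene A5 would add to fumarate diester A6 through a sandwich exciplex to give A4, which is identical with 26.
- Merits: it is the most convergent route. Retention of both alkene geometries in a face-to-face complex gives precisely the 1,2-trans/3,4-trans/cis-across pattern, and it reaches the penultimate compound of the chosen route in a handful of steps.
- Weak points: the excited stilbene mainly isomerizes, cyclizes or dimerizes. A5 is a strong donor and A6 an acceptor, so electron transfer and isomerization of A6 to its maleate isomer can erode stereospecificity. The remote side-chain centres should not bias the two faces, so the same diastereomer separation is needed, from a more complex mixture and with the chiral component spent in a dilute, low-conversion photoreaction.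
- Comparison: it is clearly shorter, by about ten steps. The chosen plan offers ground-state stereochemistry without photostationary mixtures and postpones use of the chiral component to a clean coupling.

**Alternative 3:** The cut is at C1–C4 by ring expansion. Rh2(OAc)4 would decompose diazoester A8 and a cyclopropane bond would migrate to the carbenoid carbon to give cyclobutene A7.
- Merits: the trans aryl groups are set early on a cyclopropane and carried through a stereoretentive shift, and no carbons have to be excised later.
- Weak points: A7 lacks both C1 and C2 stereocentres. The tetrasubstituted alkene would need net trans delivery of hydrogen, each trans to the neighbouring aryl group, which hydrogenation cannot do, so the same ortho-oxygen lactone relay is still required (hence the MOM groups in A7). Cyclopropylcarbenoids also fragment to alkene plus alkyne, and the electron-rich rings and acetal oxygens invite Buchner, C–H insertion and ylide pathways. A8 takes several steps to make, and the methyl esters must later be exchanged at epimerizable centres.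
- Comparison: it is neither shorter nor more selective. The chosen cascade fixes all four ring centres in one step, where this road fixes two.

Key step: step 6

## Route

Step 1
Reactants: 1 2,4,5-trihydroxybenzaldehyde
Product: 2 4,5-bis(benzyloxy)-2-hydroxybenzaldehyde
Conditions: BnBr (2.1 equiv), K2CO3 (2.1 equiv), DMF, 0 °C to rt, argon
Reagents that add atoms: benzyl bromide, BrCc1ccccc1
Why: Williamson etherification; the 2-hydroxyl is hydrogen-bonded to the formyl group and is the least nucleophilic of the three, so two equivalents of base and halide should alkylate O4 and O5 only.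

Step 2
Reactants: 2 4,5-bis(benzyloxy)-2-hydroxybenzaldehyde
Product: 3 4,5-bis(benzyloxy)-2-(methoxymethoxy)benzaldehyde
Conditions: MOMCl, i-Pr2NEt, CH2Cl2, 0 °C to rt
Reagents that add atoms: chloromethyl methyl ether, COCCl
Why: standard acetal protection of a phenol; MOM is orthogonal to benzyl and survives the chromium, palladium, copper, osmium and chlorite steps that follow.

Step 3
Reactants: 3 4,5-bis(benzyloxy)-2-(methoxymethoxy)benzaldehyde
Product: 4 1,2-bis(benzyloxy)-4-[(E)-2-iodoethenyl]-5-(methoxymethoxy)benzene
Conditions: CrCl2, CHI3, THF, 0 °C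
Reagents that add atoms: iodoform, IC(I)I
Why: Takai iodo-olefination; addition of the geminal dichromium species and anti elimination give the (E)-vinyl iodide, reliably so for aromatic aldehydes.

Step 4
Reactants: 4 (E)-vinyl iodide; 5 trimethylsilylacetylene
Product: 6 {(3E)-4-[4,5-bis(benzyloxy)-2-(methoxymethoxy)phenyl]but-3-en-1-yn-1-yl}trimethylsilane
Conditions: Pd(PPh3)2Cl2 (cat.), CuI (cat.), Et3N, THF, rt
Reagents that add atoms: none
Why: Sonogashira coupling of a vinyl iodide proceeds at room temperature with retention of the E geometry.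

Step 5
Reactants: 6 silyl enyne (two molecules are coupled)
Product: 8 (1E,7E)-1,8-bis[4,5-bis(benzyloxy)-2-(methoxymethoxy)phenyl]octa-1,7-diene-3,5-diyne, via terminal enyne 7 (not isolated)
Conditions: K2CO3 (cat.), MeOH–THF, rt; then CuCl (cat.), TMEDA, O2 (1 atm), acetone, rt
Reagents that add atoms: {(3E)-4-[4,5-bis(benzyloxy)-2-(methoxymethoxy)phenyl]but-3-en-1-yn-1-yl}trimethylsilane (second molecule of 6), COCOc1cc(OCc2ccccc2)c(OCc2ccccc2)cc1/C=C/C#C[Si](C)(C)C
Why: methanolysis of the C–Si bond followed by Glaser–Hay oxidative homocoupling, which joins two molecules of terminal enyne 7 at their alkyne termini to give the symmetric diyne; telescoping avoids storing the sensitive enyne 7.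

Step 6
Reactants: 8 (E,E)-dienediyne
Product: 11 rac-(1R,6S,7S,8S)-7,8-bis[4,5-bis(benzyloxy)-2-(methoxymethoxy)phenyl]bicyclo[4.2.0]octa-2,4-diene, via tetraene 9 (not isolated), via cyclooctatriene 10 (not isolated)
Conditions: H2 (1 atm), Pd/CaCO3 poisoned with Pb(OAc)2, quinoline, EtOAc, rt; filter; then PhMe, 70 °C
Reagents that add atoms: none
Why: Syn delivery of hydrogen to both triple bonds on the lead-poisoned palladium surface gives the (1E,3Z,5Z,7E)-tetraene 9, the same semi-hydrogenation of an (E,E)-dienediyne that is the established entry to thermal 8π–6π cascades. Tetraene 9 is a thermally allowed 8π system: conrotatory closure through a helical transition state joins its termini (the future C3–C4 bond) and forms the eight-membered ring of 10, and because both terminal aryl groups are E they finish trans; the two helical senses are mirror images, so 10 is racemic. The all-cis triene of 10 then closes by thermal 6π disrotation (the future C1–C2 bond), which forms the four- and six-membered rings and can only give their cis fusion. With trans aryl groups the two faces of the triene are related by the twofold axis of 10, so only one diastereomer of 11 is possible and no torquoselectivity is needed. All four stereocentres are thus set by alkene geometry: C3 and C4 by the E,E termini and conrotation, C1 and C2 (cis, one still to be inverted) by disrotation. The selectivity the step needs is geometric purity of 9, secured by the E-selective Takai step, stereoretentive couplings and syn hydrogenation, with quinoline and monitored hydrogen uptake guarding against over-reduction. Warming after filtration completes the 6π closure and draws the triene–bicycle equilibrium to the bicyclic side, which 7,8-disubstitution favours.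

Step 7
Reactants: 11 bicyclo[4.2.0]octa-2,4-diene
Product: 13 rac-(1R,2S,3R,4R)-3,4-bis[4,5-bis(benzyloxy)-2-(methoxymethoxy)phenyl]cyclobutane-1,2-dicarbaldehyde, via tetraol 12 (not isolated)
Conditions: OsO4 (cat.), N-methylmorpholine N-oxide, acetone–H2O, rt; then NaIO4, THF–H2O, 0 °C
Reagents that add atoms: osmium tetroxide, O=[Os](=O)(=O)=O; N-methylmorpholine N-oxide, C[N+]1([O-])CCOCC1; water, O
Why: Upjohn dihydroxylation of both alkenes of the diene, then periodate cleavage of the three vicinal-diol C–C bonds, excises the two central diene carbons as formic acid and leaves the cis-dialdehyde. Neither reagent attacks alkoxyarenes, and the near-neutral cleavage should not epimerize C1 or C2 (13 is used crude).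

Step 8
Reactants: 13 cis-dialdehyde
Product: 14 rac-(1R,2S,3R,4R)-3,4-bis[4,5-bis(benzyloxy)-2-(methoxymethoxy)phenyl]cyclobutane-1,2-dicarboxylic acid
Conditions: NaClO2, NaH2PO4, 2-methyl-2-butene, t-BuOH–THF–H2O, 0 °C to rt
Reagents that add atoms: sodium chlorite, [Na+].[O-]Cl=O
Why: Pinnick oxidation is buffered and non-enolizing, so the cis arrangement is kept; the alkene scavenger removes HOCl before it can chlorinate the electron-rich rings.

Step 9
Reactants: 14 cis-diacid
Product: 16 rac-6,7-bis(benzyloxy)-1-[4,5-bis(benzyloxy)-2-hydroxyphenyl]-3-oxo-1,2,2a,8b-tetrahydro-3H-cyclobuta[c]chromene-2-carboxylic acid (monolactone acid), via bisphenol diacid 15 (not isolated)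
Conditions: ZnBr2, n-PrSH, CH2Cl2, 0 °C to rt; then TsOH·H2O (cat.), PhMe, 50 °C
Reagents that add atoms: none
Why: Lewis acid/thiol cleavage of the aryl MOM ethers frees the ortho-phenols, the thiol capturing the methoxymethyl cation before it can alkylate the activated rings. Only the C1 carboxyl is cis to a hydroxyaryl group (on C4), so acid-catalysed lactonization closes one cis-fused six-membered lactone and leaves the C2 acid, trans to the C3 aryl, free.

Step 10
Reactants: 16 monolactone acid
Product: 18 rac-2,3,10,11-tetrakis(benzyloxy)-6a,6b,12b,12c-tetrahydrocyclobuta[1,2-c:4,3-c']dichromene-6,7-dione (anti head-to-head bislactone), via ketene 17 (not isolated)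
Conditions: 2-chloro-1-methylpyridinium iodide, Et3N, MeCN, reflux, high dilution (slow addition of 16)
Reagents that add atoms: none
Why: Mukaiyama lactonization used with deliberate stereomutation: the 2-acyloxypyridinium salt of the C2 acid cannot reach the C3 phenol while trans to it, but triethylamine removes its α-hydrogen to give ketene 17 (the usual way this reagent makes ketenes from acids), which is planar at C2. Intramolecular addition of the phenol and protonation should give only the cis-fused lactone, a trans-fused six–four lactone being far more strained, so C2 is inverted and locked; this parallels the known conversion of trans-cyclobutane-1,2-dicarboxylic acids into cis anhydrides through activated acyl derivatives. C1 is protected by its existing cis-fused lactone.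

Step 11
Reactants: 18 bislactone
Product: 20 diallyl rac-(1R,2R,3R,4R)-3,4-bis[4,5-bis(benzyloxy)-2-{[(trifluoromethyl)sulfonyl]oxy}phenyl]cyclobutane-1,2-dicarboxylate, via bisphenol diallyl ester 19 (not isolated)
Conditions: allyl alcohol (excess), Cs2CO3, THF, 0 °C to rt; then PhNTf2, 0 °C to rt
Reagents that add atoms: allyl alcohol, C=CCO; N-phenylbis(trifluoromethanesulfonimide), O=S(=O)(N(c1ccccc1)S(=O)(=O)C(F)(F)F)C(F)(F)F
Why: base-catalysed alcoholysis of the two aryl-ester lactones by a primary alcohol in excess, the ring opening known for anti head-to-head coumarin dimers; the phenoxides are triflated in the same flask before they can re-close. Carbonate at room temperature should not enolize the ester α-carbons, so the 1,2-trans, cis-to-aryl array is kept.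

Step 12
Reactants: 20 diallyl ester bistriflate
Product: 22 rac-(1R,2R,3R,4R)-3,4-bis[3,4-bis(benzyloxy)phenyl]cyclobutane-1,2-dicarboxylic acid, via diacid bistriflate 21 (not isolated)
Conditions: Pd(OAc)2, 1,1'-bis(diphenylphosphino)ferrocene, HCO2H, Et3N, DMF, rt then 70 °C
Reagents that add atoms: none
Why: zerovalent palladium with triethylammonium formate first cleaves the allyl esters through π-allyl complexes (Tsuji–Trost deallylation with hydride capture) and, on warming, reduces the aryl triflates by oxidative addition, formate decarboxylation and C–H reductive elimination. Benzyl ethers and the ring stereocentres are untouched.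

Step 13
Reactants: 23 (R)-3-(3,4-dihydroxyphenyl)lactic acid (danshensu)
Product: 24 benzyl (2R)-3-[3,4-bis(benzyloxy)phenyl]-2-hydroxypropanoate
Conditions: BnBr (3.3 equiv), K2CO3, DMF, rt, argon
Reagents that add atoms: benzyl bromide, BrCc1ccccc1
Why: carbonate deprotonates only the acid and the two phenols, so O-alkylation gives the benzyl ester bis(benzyl ether) and leaves the secondary alcohol free; the stereocentre is not involved.

Step 14
Reactants: 22 racemic diacid; 24 protected (R)-danshensu (two molecules are esterified)
Product: 26 bis[(2R)-1-(benzyloxy)-3-[3,4-bis(benzyloxy)phenyl]-1-oxopropan-2-yl] (1R,2R,3R,4R)-3,4-bis[3,4-bis(benzyloxy)phenyl]cyclobutane-1,2-dicarboxylate, via bis(acid chloride) 25 (not isolated)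
Conditions: (COCl)2, DMF (cat.), CH2Cl2, 0 °C to rt; concentrate; then 24 (2.5 equiv), pyridine, 4-(dimethylamino)pyridine (cat.), CH2Cl2, −20 °C to rt; chromatographic separation of the two diastereomers
Reagents that add atoms: benzyl (2R)-3-[3,4-bis(benzyloxy)phenyl]-2-hydroxypropanoate (second molecule of 24), O[C@H](Cc1ccc(OCc2ccccc2)c(OCc2ccccc2)c1)C(=O)OCc1ccccc1
Why: twofold acylation of a secondary α-hydroxy ester by a cyclobutane-1,2-dicarbonyl dichloride, one molecule of 24 per acyl chloride, with pyridine as the only base, which avoids the trialkylamine-induced ketene formation that would stereomutate C1/C2. Racemic 22 and enantiopure 24 give two diastereomeric bis-esters that behave as lactate-type resolving esters and should separate on silica; the one with the (1R,2R,3R,4R) ring is 26, assigned by chiroptical comparison of derived 27 with the natural product.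

Step 15
Reactants: 26 decabenzyl-protected target
Product: 27 bis[(1R)-1-carboxy-2-(3,4-dihydroxyphenyl)ethyl] (1R,2R,3R,4R)-3,4-bis(3,4-dihydroxyphenyl)cyclobutane-1,2-dicarboxylate (CNP0163929.1)
Conditions: H2 (1 atm), Pd/C, THF–MeOH, rt
Reagents that add atoms: none
Why: neutral hydrogenolysis of eight benzyl ethers and two benzyl esters releases the catechols and acids last; the cyclobutane and the aliphatic esters are inert to Pd/C at atmospheric pressure.

## Compound list

1 | 2,4,5-trihydroxybenzaldehyde | O=Cc1cc(O)c(O)cc1O | starting material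
2 | 4,5-bis(benzyloxy)-2-hydroxybenzaldehyde | O=Cc1cc(OCc2ccccc2)c(OCc2ccccc2)cc1O | intermediate
3 | 4,5-bis(benzyloxy)-2-(methoxymethoxy)benzaldehyde | O=Cc1cc(OCc2ccccc2)c(OCc2ccccc2)cc1OCOC | intermediate
4 | 1,2-bis(benzyloxy)-4-[(E)-2-iodoethenyl]-5-(methoxymethoxy)benzene | COCOc1cc(OCc2ccccc2)c(OCc2ccccc2)cc1/C=C/I | intermediate
5 | trimethylsilylacetylene | C#C[Si](C)(C)C | starting material
6 | {(3E)-4-[4,5-bis(benzyloxy)-2-(methoxymethoxy)phenyl]but-3-en-1-yn-1-yl}trimethylsilane | COCOc1cc(OCc2ccccc2)c(OCc2ccccc2)cc1/C=C/C#C[Si](C)(C)C | intermediate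
7 | 1,2-bis(benzyloxy)-4-[(1E)-but-1-en-3-yn-1-yl]-5-(methoxymethoxy)benzene (terminal enyne; not isolated) | COCOc1cc(OCc2ccccc2)c(OCc2ccccc2)cc1/C=C/C#C | intermediate
8 | (1E,7E)-1,8-bis[4,5-bis(benzyloxy)-2-(methoxymethoxy)phenyl]octa-1,7-diene-3,5-diyne | COCOc1cc(OCc2ccccc2)c(OCc2ccccc2)cc1/C=C/C#CC#C/C=C/c1cc(OCc2ccccc2)c(OCc2ccccc2)cc1OCOC | intermediate
9 | (1E,3Z,5Z,7E)-1,8-bis[4,5-bis(benzyloxy)-2-(methoxymethoxy)phenyl]octa-1,3,5,7-tetraene (not isolated) | COCOc1cc(OCc2ccccc2)c(OCc2ccccc2)cc1/C=C/C=C\C=C/C=C/c1cc(OCc2ccccc2)c(OCc2ccccc2)cc1OCOC | intermediate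
10 | rac-trans-7,8-bis[4,5-bis(benzyloxy)-2-(methoxymethoxy)phenyl]cycloocta-1,3,5-triene, all ring alkenes Z (not isolated) | COCOc1cc(OCc2ccccc2)c(OCc2ccccc2)cc1[C@H]1/C=C\C=C/C=C\[C@@H]1c1cc(OCc2ccccc2)c(OCc2ccccc2)cc1OCOC | intermediate
11 | rac-(1R,6S,7S,8S)-7,8-bis[4,5-bis(benzyloxy)-2-(methoxymethoxy)phenyl]bicyclo[4.2.0]octa-2,4-diene (cis ring fusion, trans aryl groups) | C1=C[C@H]2[C@@H](C=C1)[C@H](c1cc(OCc3ccccc3)c(OCc3ccccc3)cc1OCOC)[C@H]2c1cc(OCc2ccccc2)c(OCc2ccccc2)cc1OCOC | intermediate
12 | rac-7,8-bis[4,5-bis(benzyloxy)-2-(methoxymethoxy)phenyl]bicyclo[4.2.0]octane-2,3,4,5-tetrol (cis fusion, trans aryls; diastereomer mixture at the four carbinol carbons, left undefined; not isolated) | OC1C(O)[C@H]2[C@@H](C(O)C1O)[C@H](c1cc(OCc3ccccc3)c(OCc3ccccc3)cc1OCOC)[C@H]2c1cc(OCc2ccccc2)c(OCc2ccccc2)cc1OCOC | intermediate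
13 | rac-(1R,2S,3R,4R)-3,4-bis[4,5-bis(benzyloxy)-2-(methoxymethoxy)phenyl]cyclobutane-1,2-dicarbaldehyde | O=C[C@H]1[C@@H](C=O)[C@H](c2cc(OCc3ccccc3)c(OCc3ccccc3)cc2OCOC)[C@H]1c1cc(OCc2ccccc2)c(OCc2ccccc2)cc1OCOC | intermediate
14 | rac-(1R,2S,3R,4R)-3,4-bis[4,5-bis(benzyloxy)-2-(methoxymethoxy)phenyl]cyclobutane-1,2-dicarboxylic acid | OC(=O)[C@H]1[C@@H](C(=O)O)[C@H](c2cc(OCc3ccccc3)c(OCc3ccccc3)cc2OCOC)[C@H]1c1cc(OCc2ccccc2)c(OCc2ccccc2)cc1OCOC | intermediate
15 | rac-(1R,2S,3R,4R)-3,4-bis[4,5-bis(benzyloxy)-2-hydroxyphenyl]cyclobutane-1,2-dicarboxylic acid (not isolated) | OC(=O)[C@H]1[C@@H](C(=O)O)[C@H](c2cc(OCc3ccccc3)c(OCc3ccccc3)cc2O)[C@H]1c1cc(OCc2ccccc2)c(OCc2ccccc2)cc1O | intermediate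
16 | rac-6,7-bis(benzyloxy)-1-[4,5-bis(benzyloxy)-2-hydroxyphenyl]-3-oxo-1,2,2a,8b-tetrahydro-3H-cyclobuta[c]chromene-2-carboxylic acid (cis-fused lactone; 2,2a-cis; 1,2-trans; 1,8b-trans) | O=C1Oc2cc(OCc3ccccc3)c(OCc3ccccc3)cc2[C@H]2[C@@H]1[C@@H](C(=O)O)[C@@H]2c1cc(OCc2ccccc2)c(OCc2ccccc2)cc1O | intermediate
17 | rac-6,7-bis(benzyloxy)-1-[4,5-bis(benzyloxy)-2-hydroxyphenyl]-2-(oxomethylidene)-1,2,2a,8b-tetrahydro-3H-cyclobuta[c]chromen-3-one (ketene; not isolated) | O=C1Oc2cc(OCc3ccccc3)c(OCc3ccccc3)cc2[C@H]2[C@@H]1C(=C=O)[C@@H]2c1cc(OCc2ccccc2)c(OCc2ccccc2)cc1O | intermediate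
18 | rac-2,3,10,11-tetrakis(benzyloxy)-6a,6b,12b,12c-tetrahydrocyclobuta[1,2-c:4,3-c']dichromene-6,7-dione (both lactones cis-fused, on opposite faces of the cyclobutane; twofold-symmetric) | O=C1Oc2cc(OCc3ccccc3)c(OCc3ccccc3)cc2[C@H]2[C@@H]1[C@H]1[C@@H]2c2cc(OCc3ccccc3)c(OCc3ccccc3)cc2OC1=O | intermediate
19 | diallyl rac-(1R,2R,3R,4R)-3,4-bis[4,5-bis(benzyloxy)-2-hydroxyphenyl]cyclobutane-1,2-dicarboxylate (present as its bis-phenoxide; not isolated) | C=CCOC(=O)[C@H]1[C@H](C(=O)OCC=C)[C@H](c2cc(OCc3ccccc3)c(OCc3ccccc3)cc2O)[C@H]1c1cc(OCc2ccccc2)c(OCc2ccccc2)cc1O | intermediate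
20 | diallyl rac-(1R,2R,3R,4R)-3,4-bis[4,5-bis(benzyloxy)-2-{[(trifluoromethyl)sulfonyl]oxy}phenyl]cyclobutane-1,2-dicarboxylate | C=CCOC(=O)[C@H]1[C@H](C(=O)OCC=C)[C@H](c2cc(OCc3ccccc3)c(OCc3ccccc3)cc2OS(=O)(=O)C(F)(F)F)[C@H]1c1cc(OCc2ccccc2)c(OCc2ccccc2)cc1OS(=O)(=O)C(F)(F)F | intermediate
21 | rac-(1R,2R,3R,4R)-3,4-bis[4,5-bis(benzyloxy)-2-{[(trifluoromethyl)sulfonyl]oxy}phenyl]cyclobutane-1,2-dicarboxylic acid (not isolated) | OC(=O)[C@H]1[C@H](C(=O)O)[C@H](c2cc(OCc3ccccc3)c(OCc3ccccc3)cc2OS(=O)(=O)C(F)(F)F)[C@H]1c1cc(OCc2ccccc2)c(OCc2ccccc2)cc1OS(=O)(=O)C(F)(F)F | intermediate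
22 | rac-(1R,2R,3R,4R)-3,4-bis[3,4-bis(benzyloxy)phenyl]cyclobutane-1,2-dicarboxylic acid | OC(=O)[C@H]1[C@H](C(=O)O)[C@H](c2ccc(OCc3ccccc3)c(OCc3ccccc3)c2)[C@H]1c1ccc(OCc2ccccc2)c(OCc2ccccc2)c1 | intermediate
23 | (R)-3-(3,4-dihydroxyphenyl)lactic acid (danshensu) | O[C@H](Cc1ccc(O)c(O)c1)C(=O)O | starting material
24 | benzyl (2R)-3-[3,4-bis(benzyloxy)phenyl]-2-hydroxypropanoate | O[C@H](Cc1ccc(OCc2ccccc2)c(OCc2ccccc2)c1)C(=O)OCc1ccccc1 | intermediate
25 | rac-(1R,2R,3R,4R)-3,4-bis[3,4-bis(benzyloxy)phenyl]cyclobutane-1,2-dicarbonyl dichloride (not isolated) | ClC(=O)[C@H]1[C@H](C(Cl)=O)[C@H](c2ccc(OCc3ccccc3)c(OCc3ccccc3)c2)[C@H]1c1ccc(OCc2ccccc2)c(OCc2ccccc2)c1 | intermediate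
26 | bis[(2R)-1-(benzyloxy)-3-[3,4-bis(benzyloxy)phenyl]-1-oxopropan-2-yl] (1R,2R,3R,4R)-3,4-bis[3,4-bis(benzyloxy)phenyl]cyclobutane-1,2-dicarboxylate | O=C(O[C@H](Cc1ccc(OCc2ccccc2)c(OCc2ccccc2)c1)C(=O)OCc1ccccc1)[C@H]1[C@H](C(=O)O[C@H](Cc2ccc(OCc3ccccc3)c(OCc3ccccc3)c2)C(=O)OCc2ccccc2)[C@H](c2ccc(OCc3ccccc3)c(OCc3ccccc3)c2)[C@H]1c1ccc(OCc2ccccc2)c(OCc2ccccc2)c1 | intermediate
27 | bis[(1R)-1-carboxy-2-(3,4-dihydroxyphenyl)ethyl] (1R,2R,3R,4R)-3,4-bis(3,4-dihydroxyphenyl)cyclobutane-1,2-dicarboxylate (CNP0163929.1) | O=C(O[C@H](Cc1ccc(O)c(O)c1)C(=O)O)[C@H]1[C@H](C(=O)O[C@H](Cc2ccc(O)c(O)c2)C(=O)O)[C@H](c2ccc(O)c(O)c2)[C@H]1c1ccc(O)c(O)c1 | target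

## Step count and least certain steps

Total steps: 15. Longest linear sequence: 14 (steps 1–12, 14 and 15, from 1); step 13 is a one-step side branch.

**Key step (step 6).** The semi-hydrogenation may not be cleanly twofold and syn: a Z-alkene may be over-reduced once formed, or isomerize on the metal. That would feed geometrically impure tetraene into a cascade whose outcome depends only on geometry. The triene–bicycle equilibrium may also not lie wholly on the bicyclic side. The fallback assembles the tetraene without any reduction. Setting out from vinyl iodide 4, Stille coupling with an excess of (Z)-1,2-bis(tributylstannyl)ethene (Pd(PPh3)4, CuI, DMF, rt) would give tributyl{(1Z,3E)-4-[4,5-bis(benzyloxy)-2-(methoxymethoxy)phenyl]buta-1,3-dien-1-yl}stannane F1 with retention at both alkenes. CuCl-mediated oxidative homocoupling of F1 (DMF, rt) would form the central bond with retention and give tetraene 9, which cyclizes in the same flask, rejoining the route at 11.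

**Step 10.** The activated C2 acyl group, unable to reach its phenol while trans, may acylate a second molecule (oligoester formation) faster than it loses its hindered α-hydrogen; stereomutation would then lag behind consumption of the activated ester. The fallback separates stereomutation from activation. From 16, thioesterification (PhSH, EDC·HCl, DMAP cat., CH2Cl2, 0 °C) would give the isolable S-phenyl thioester of 16, F2. Treatment with DBU in THF at room temperature would equilibrate the more acidic thioester α-centre through its enolate, and the epimer whose acyl group is cis to the C3 phenoxide would be drained by intramolecular acyl transfer with loss of thiophenolate, returning to the route at 18.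

**Step 11.** Re-closure of the phenoxide ester to the lactone may outpace triflation, or the second lactone may open incompletely, leaving lactone/triflate mixtures. The fallback removes the reversibility by lowering the oxidation level. From 18, LiAlH4 (THF, 0 °C) would reduce both lactones to rac-{3,4-bis[4,5-bis(benzyloxy)-2-hydroxyphenyl]cyclobutane-1,2-diyl}dimethanol F3, which cannot re-close. Selective phenol triflation (PhNTf2, K2CO3, THF) would give the bistriflate diol F4, and palladium/formate reduction as in step 12 would give rac-{3,4-bis[3,4-bis(benzyloxy)phenyl]cyclobutane-1,2-diyl}dimethanol F5. Oxidation of the two primary alcohols (TEMPO cat., PhI(OAc)2, MeCN–H2O) would return to the route at 22.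

**Step 14.** C1 or C2 may stereomutate while both carboxyls are activated (enolization of the acyl chloride or acylpyridinium), or the reaction may stall at the monoester because the second acylation is hindered. The fallback activates the alcohol instead of the acid. L-DOPA would be diazotized (NaNO2, aqueous H2SO4, 0 °C, retention through the α-lactone) to (S)-3-(3,4-dihydroxyphenyl)lactic acid F6 and benzylated as in step 13 to benzyl (2S)-3-[3,4-bis(benzyloxy)phenyl]-2-hydroxypropanoate F7. Mitsunobu esterification of diacid 22 with two molecules of F7 (PPh3, diisopropyl azodicarboxylate, THF, 0 °C to rt) displaces the activated hydroxyl with inversion and gives the (R)-configured esters without activating the ring carboxyls. After the same diastereomer separation it rejoins the route at 26.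

**Step 1.** Regiocontrol may be lost (benzylation at O2, or incomplete alkylation), and the electron-rich triol may oxidize in air under base. The fallback protects everything and then removes one group. From 1, exhaustive benzylation (BnBr excess, K2CO3, DMF) would give 2,4,5-tris(benzyloxy)benzaldehyde F8. Chelation-controlled cleavage of only the ortho benzyl ether (MgBr2·OEt2, PhMe–Et2O, reflux) would return to the route at 2.

## Further compounds

F1 | step 6 | tributyl{(1Z,3E)-4-[4,5-bis(benzyloxy)-2-(methoxymethoxy)phenyl]buta-1,3-dien-1-yl}stannane | CCCC[Sn](CCCC)(CCCC)/C=C\C=C\c1cc(OCc2ccccc2)c(OCc2ccccc2)cc1OCOC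
F2 | step 10 | S-phenyl rac-6,7-bis(benzyloxy)-1-[4,5-bis(benzyloxy)-2-hydroxyphenyl]-3-oxo-1,2,2a,8b-tetrahydro-3H-cyclobuta[c]chromene-2-carbothioate (configuration of 16) | O=C1Oc2cc(OCc3ccccc3)c(OCc3ccccc3)cc2[C@H]2[C@@H]1[C@@H](C(=O)Sc1ccccc1)[C@@H]2c1cc(OCc2ccccc2)c(OCc2ccccc2)cc1O
F3 | step 11 | rac-{3,4-bis[4,5-bis(benzyloxy)-2-hydroxyphenyl]cyclobutane-1,2-diyl}dimethanol (relative configuration of 22) | OC[C@H]1[C@H](CO)[C@H](c2cc(OCc3ccccc3)c(OCc3ccccc3)cc2O)[C@H]1c1cc(OCc2ccccc2)c(OCc2ccccc2)cc1O
F4 | step 11 | rac-{3,4-bis[4,5-bis(benzyloxy)-2-{[(trifluoromethyl)sulfonyl]oxy}phenyl]cyclobutane-1,2-diyl}dimethanol (relative configuration of 22) | OC[C@H]1[C@H](CO)[C@H](c2cc(OCc3ccccc3)c(OCc3ccccc3)cc2OS(=O)(=O)C(F)(F)F)[C@H]1c1cc(OCc2ccccc2)c(OCc2ccccc2)cc1OS(=O)(=O)C(F)(F)F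
F5 | step 11 | rac-{3,4-bis[3,4-bis(benzyloxy)phenyl]cyclobutane-1,2-diyl}dimethanol (relative configuration of 22) | OC[C@H]1[C@H](CO)[C@H](c2ccc(OCc3ccccc3)c(OCc3ccccc3)c2)[C@H]1c1ccc(OCc2ccccc2)c(OCc2ccccc2)c1
F6 | step 14 | (S)-3-(3,4-dihydroxyphenyl)lactic acid | O[C@@H](Cc1ccc(O)c(O)c1)C(=O)O
F7 | step 14 | benzyl (2S)-3-[3,4-bis(benzyloxy)phenyl]-2-hydroxypropanoate | O[C@@H](Cc1ccc(OCc2ccccc2)c(OCc2ccccc2)c1)C(=O)OCc1ccccc1
F8 | step 1 | 2,4,5-tris(benzyloxy)benzaldehyde | O=Cc1cc(OCc2ccccc2)c(OCc2ccccc2)cc1OCc1ccccc1
A1 | alternative 1 | (1R,2R,3R,4R)-3,4-bis[3,4-bis(benzyloxy)phenyl]-N,N'-di(quinolin-8-yl)cyclobutane-1,2-dicarboxamide | O=C(Nc1cccc2cccnc12)[C@H]1[C@H](C(=O)Nc2cccc3cccnc23)[C@H](c2ccc(OCc3ccccc3)c(OCc3ccccc3)c2)[C@H]1c1ccc(OCc2ccccc2)c(OCc2ccccc2)c1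
A2 | alternative 1 | (1R,2R)-N,N'-di(quinolin-8-yl)cyclobutane-1,2-dicarboxamide | O=C(Nc1cccc2cccnc12)[C@H]1[C@H](C(=O)Nc2cccc3cccnc23)CC1
A3 | alternative 1 | 1,2-bis(benzyloxy)-4-iodobenzene | Ic1ccc(OCc2ccccc2)c(OCc2ccccc2)c1
A4 | alternative 2 | bis[(2R)-1-(benzyloxy)-3-[3,4-bis(benzyloxy)phenyl]-1-oxopropan-2-yl] (1R,2R,3R,4R)-3,4-bis[3,4-bis(benzyloxy)phenyl]cyclobutane-1,2-dicarboxylate (identical with 26) | O=C(O[C@H](Cc1ccc(OCc2ccccc2)c(OCc2ccccc2)c1)C(=O)OCc1ccccc1)[C@H]1[C@H](C(=O)O[C@H](Cc2ccc(OCc3ccccc3)c(OCc3ccccc3)c2)C(=O)OCc2ccccc2)[C@H](c2ccc(OCc3ccccc3)c(OCc3ccccc3)c2)[C@H]1c1ccc(OCc2ccccc2)c(OCc2ccccc2)c1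
A5 | alternative 2 | (E)-3,3',4,4'-tetrakis(benzyloxy)stilbene | c1ccc(COc2ccc(/C=C/c3ccc(OCc4ccccc4)c(OCc4ccccc4)c3)cc2OCc2ccccc2)cc1
A6 | alternative 2 | bis[(2R)-1-(benzyloxy)-3-[3,4-bis(benzyloxy)phenyl]-1-oxopropan-2-yl] fumarate | O=C(/C=C/C(=O)O[C@H](Cc1ccc(OCc2ccccc2)c(OCc2ccccc2)c1)C(=O)OCc1ccccc1)O[C@H](Cc1ccc(OCc2ccccc2)c(OCc2ccccc2)c1)C(=O)OCc1ccccc1
A7 | alternative 3 | dimethyl rac-trans-3,4-bis[4,5-bis(benzyloxy)-2-(methoxymethoxy)phenyl]cyclobut-1-ene-1,2-dicarboxylate | COC(=O)C1=C(C(=O)OC)[C@H](c2cc(OCc3ccccc3)c(OCc3ccccc3)cc2OCOC)[C@H]1c1cc(OCc2ccccc2)c(OCc2ccccc2)cc1OCOC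
A8 | alternative 3 | methyl rac-trans-2,3-bis[4,5-bis(benzyloxy)-2-(methoxymethoxy)phenyl]-1-(1-diazo-2-methoxy-2-oxoethyl)cyclopropane-1-carboxylate | COC(=O)C(=[N+]=[N-])C1(C(=O)OC)[C@H](c2cc(OCc3ccccc3)c(OCc3ccccc3)cc2OCOC)[C@H]1c1cc(OCc2ccccc2)c(OCc2ccccc2)cc1OCOC
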